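(The earlier runs and the new flask are calculated with made-up constants, noise included.)

A small charge of dissolved material is what you are watching here: 0.10 M of solid substrate goes in, but the late readings of both runs show c(starting material) near 12.1 mM.

| flask | solid substrate | partner | remark | time |
|---|---|---|---|---|
| gamma | 0.10 M | 0.074 M | run made earlier |  |
| epsilon | 0.10 M | 0.17 M | run made earlier |  |
| flask | 0.10 M | 0.110 M |  | 15 min |

- gamma (time / min: target / %, starting material / %): 1.33: 5.2, 9.1; 3.00: 4.9, 12.3; 8.00: 5.0, 12.1; 20.0: 5.2, 11.6
- epsilon (time / min: target / %, starting material / %): 1.33: 6.1, 8.9; 3.00: 6.5, 11.2; 8.00: 6.5, 12.2; 20.0: 6.2, 12.5

(each reading ± 0.3 percentage points)

- given per volume of solution although it is solid: solid substrate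
- the numbers in the tables scatter with a standard deviation of 0.3 percentage points
- candidate steps: 2 partner -> self-condensation product; solid substrate <-> starting material; starting material + partner -> target; starting material + partner -> isomer of the product; partner -> decomposed reagent
- at the start none of the solid substrate is in solution
- what has only dissolved of solid substrate counts as not reacted
- starting material means what is dissolved; the solid is not counted in it
- the reaction counts as stopped when no species that holds the solid substrate changes by six tenths of a point or more over the second half of the time

1. which holds at 15 min: what has brought the reaction to rest, or that it has not come to rest (for what has run out or reacted, a solid counts together with what of it has only dissolved) (all of the solid substrate has reacted / the partner has run out first / forward and back rates have come level / it is still moving)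
2. how much target there is at 15 min, in percent of the solid substrate charged
3. how much starting material there is at 15 min, in percent of the solid substrate charged
4. amount of target if the flask were left three thousand times as long, in percent of the solid substrate charged

Climb the time scales from the fastest. Target is level from the first reading: the gamma run has 5.2% at 1.33 min and 5.2% at 20.0 min. Solid remains, so I take the partner as the limiting reagent, with a lifetime under 1.33 min.

Next comes the refill. In the gamma run, starting material still climbs from 9.1% to 12.3% at 3.00 min, then holds.

The asked 15 min is 5.00 times that reading time, so I expect a still flask.

What remains is how much target the partner yields in its short life. Keep that as a concentration: I expect the solution to feel the cap on starting material, 12.1 mM, which is less than the solid charge. Averaged plateaus are 5.08 mM at 0.074 M and 6.33 mM at 0.17 M. Interpolating in ln c(partner) gives the flask 5.67 mM, the plateau c(target) bought by this partner charge. That is 5.67% target, with 12.1% starting material.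

The forecast gives the partner has run out first, 5.7%, 12.1% and 5.7% for the long wait, saying “Target formation has therefore stopped because the partner is gone”.

The flask gives the partner has run out first, with 0% of the partner left, 5.93% target, 12.0% starting material, and 5.93% after the long wait.

    2 partner → self-condensation product (k = 0.400 /M/s)
    solid substrate ⇌ starting material, rate k2*(cs2 - [starting material]) while solid is left; crystals form when [starting material] > cs2 (solubility = 12.0 mM, k = 0.0320 /s)
    starting material + partner → target (k = 5.50 /M/s)
    starting material + partner → isomer of the product (k = 4.80 /M/s)
    partner → decomposed reagent (k = 0.0500 /s)

Now take the neighbouring flask with 0.040 M of solid substrate and the same partner charge. Carrying 5.67 mM over, the reckoning reads 14.2% target, and 12.1 mM reads 30.2% starting material. That flask gives 14.8% target and 30.0% starting material at 15 min, with 0% of its partner left. Of its solid substrate, 72% remains, solid or dissolved.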